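Assumption: the SMILES is read as (2R,3R,4R), which is 2,3-cis-3,4-trans (2-aryl and 3-OH on one face, 4-aryl on the other); piceatannol and the two benzyl-protected aromatic building blocks are bought.

**Retrosynthetic overview**
- Last bond: C4–C(aryl), by a biomimetic Friedel–Crafts reaction of piceatannol with the C4 cation of a 2,3-cis flavan-3,4-diol; the 3-OH steers the aryl group trans, which sets 4R.
- The 2,3-cis diol comes from a flavonol triacetate by a proposed Rh-catalysed asymmetric syn-hydrogenation of C2=C3 (sets C2 and C3), then ketone reduction and deacetylation.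
- The flavonol comes from a chalcone (Algar–Flynn–Oyamada), and the chalcone from an acetophenone and a benzaldehyde.
- Ring order: rings A and B and both stilbene rings are bought; ring C is closed as a pyranone in step 2 and saturated in steps 5 and 6.

**Route**

Step 1
Reactants: 1 1-[4-(benzyloxy)-2-hydroxyphenyl]ethan-1-one; 2 4-(benzyloxy)benzaldehyde
Product: 4 chalcone (2E)-1-[4-(benzyloxy)-2-hydroxyphenyl]-3-[4-(benzyloxy)phenyl]prop-2-en-1-one, via aldol adduct 3 (not isolated)
Conditions: KOH (50% aq), EtOH/THF, rt, 36 h; then HCl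
Reagents that add atoms: none
Why: Claisen–Schmidt (crossed aldol) condensation, in which the acetophenone enolate adds to the non-enolisable aldehyde and E1cB dehydration of aldol 3 gives the favoured E-enone; no stereocentre is kept.

Step 2
Reactants: 4 chalcone (2E)-1-[4-(benzyloxy)-2-hydroxyphenyl]-3-[4-(benzyloxy)phenyl]prop-2-en-1-one
Product: 6 7-(benzyloxy)-2-[4-(benzyloxy)phenyl]-3-hydroxy-4H-chromen-4-one, via racemic trans-dihydroflavonol 5 (not isolated)
Conditions: H2O2 (30% aq, 2.5 equiv), NaOH (2 M aq), MeOH/THF, 0 °C → rt; then HCl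
Reagents that add atoms: hydrogen peroxide, OO
Why: Algar–Flynn–Oyamada reaction, in which the phenoxide closes ring C by oxa-Michael addition while the enolate is hydroxylated to dihydroflavonol 5, which the alkaline peroxide dehydrogenates to the flavonol; a chalcone with no 6'-substituent gives flavonol, not aurone.

Step 3
Reactants: 6 7-(benzyloxy)-2-[4-(benzyloxy)phenyl]-3-hydroxy-4H-chromen-4-one
Product: 7 resokaempferol (3,7-dihydroxy-2-(4-hydroxyphenyl)-4H-chromen-4-one)
Conditions: H2 (1 atm), Pd/C (10%), THF/MeOH, rt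
Reagents that add atoms: none
Why: Hydrogenolysis of the two benzyl aryl ethers over Pd/C; the pyrone C2=C3 bond of a flavonol is not reduced at 1 atm and room temperature.

Step 4
Reactants: 7 resokaempferol (3,7-dihydroxy-2-(4-hydroxyphenyl)-4H-chromen-4-one)
Product: 8 resokaempferol triacetate (2-[4-(acetyloxy)phenyl]-4-oxo-4H-chromene-3,7-diyl diacetate)
Conditions: Ac2O, pyridine, DMAP (cat.), rt
Reagents that add atoms: acetic anhydride, CC(=O)OC(C)=O
Why: DMAP-catalysed acylation of both phenols and the enolic 3-OH; this installs the 3-acyloxy group that directs step 5 and protects the phenols with groups that come off without hydrogenolysis.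

Step 5
Reactants: 8 resokaempferol triacetate (2-[4-(acetyloxy)phenyl]-4-oxo-4H-chromene-3,7-diyl diacetate)
Product: 9 (2R,3S)-2-[4-(acetyloxy)phenyl]-4-oxo-3,4-dihydro-2H-chromene-3,7-diyl diacetate (2,3-cis)
Conditions: [Rh(cod)2]BF4 (5 mol%), Me-DuPhos (5.5 mol%, whichever enantiomer gives the (2R,3S)-ketone), H2 (60 bar), CH2Cl2, 40 °C, 24 h
Reagents that add atoms: none
Why: Proposed new method: acyloxy-directed rhodium-catalysed asymmetric hydrogenation of the tetrasubstituted C2=C3 bond of a flavonol 3-ester, a substrate class on which no enantioselective hydrogenation has been shown; the 3-OAc carbonyl and the C2=C3 π bond chelate the cationic monovalent rhodium bisphospholane complex as an enol acetate does, H2 adds oxidatively, hydride migrates to C2 (the β-carbon) to give a five-membered C3–rhodium alkyl chelate and C3–H reductive elimination follows on the same face, so syn addition forces 2-aryl and 3-OAc cis while the C2-symmetric ligand quadrants choose the enantioface that gives (2R,3S); the aryl acetates make the pyrone alkene less electron-rich than in flavonol ethers and the small methyl phospholanes leave room for a tetrasubstituted alkene; closest known reaction types are Rh–bisphospholane asymmetric hydrogenation of enol esters and of tetrasubstituted dehydroamino esters, asymmetric hydrogenation of the trisubstituted C2=C3 bond of chromones and flavones, and the racemic heterogeneous hydrogenation of flavonols to cis products.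

Step 6
Reactants: 9 (2R,3S)-2-[4-(acetyloxy)phenyl]-4-oxo-3,4-dihydro-2H-chromene-3,7-diyl diacetate
Product: 10 (2R,3R,4R)-2-[4-(acetyloxy)phenyl]-4-hydroxy-3,4-dihydro-2H-chromene-3,7-diyl diacetate (all-cis)
Conditions: NaBH4 (1.2 equiv), THF/MeOH (4:1), −40 → −20 °C, 30 min; AcOH quench
Reagents that add atoms: none
Why: Borohydride ketone reduction in which hydride adds anti to the pseudo-axial 3-OAc (polar Felkin–Anh) to give mainly the 4R (3,4-cis) alcohol; the low temperature avoids C3 epimerisation, and the C4 configuration (like any 3→4 acetyl shift) is erased in steps 7 and 8.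

Step 7
Reactants: 10 (2R,3R,4R)-2-[4-(acetyloxy)phenyl]-4-hydroxy-3,4-dihydro-2H-chromene-3,7-diyl diacetate
Product: 11 (2R,3R,4R)-2-(4-hydroxyphenyl)-3,4-dihydro-2H-chromene-3,4,7-triol (epiguibourtinidol-4-ol)
Conditions: K2CO3 (0.2 equiv), degassed MeOH, 0 °C, argon; AcOH to pH 6
Reagents that add atoms: none
Why: Base-catalysed transesterification (Zemplén-type methanolysis) of two aryl acetates and one alkyl acetate; C2, C3 and C4 are not touched at 0 °C.

Step 8
Reactants: 11 (2R,3R,4R)-2-(4-hydroxyphenyl)-3,4-dihydro-2H-chromene-3,4,7-triol; 12 piceatannol (4-[(E)-2-(3,5-dihydroxyphenyl)ethenyl]benzene-1,2-diol)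
Product: 14 (2R,3R,4R)-4-{2-[(E)-2-(3,4-dihydroxyphenyl)ethenyl]-4,6-dihydroxyphenyl}-2-(4-hydroxyphenyl)-3,4-dihydro-2H-chromene-3,7-diol, via flavan-4-yl cation 13 (not isolated)
Conditions: 12 (4 equiv), 0.1 M aq HCl/EtOH (1:1), rt, 16 h, argon, dark; Sephadex LH-20
Reagents that add atoms: none
Why: Biomimetic Friedel–Crafts alkylation (SN1) in which acid ionises the 4-OH to cation 13, stabilised by the para 7-OH and the ortho ring oxygen, and the resorcinol ring of 12 attacks through C2 (para to one OH and ortho to the other, the kinetic site of 5-substituted resorcinols) from the face opposite the quasi-axial 3-OH of the 2,3-cis half-chair, giving the 3,4-trans (4R) product as in 2,3-cis proanthocyanidin couplings.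

**Compound list**
1 | 1-[4-(benzyloxy)-2-hydroxyphenyl]ethan-1-one | CC(=O)c1ccc(OCc2ccccc2)cc1O | starting material
2 | 4-(benzyloxy)benzaldehyde | O=Cc1ccc(OCc2ccccc2)cc1 | starting material
3 | 1-[4-(benzyloxy)-2-hydroxyphenyl]-3-[4-(benzyloxy)phenyl]-3-hydroxypropan-1-one (racemic aldol adduct) | O=C(CC(O)c1ccc(OCc2ccccc2)cc1)c1ccc(OCc2ccccc2)cc1O | intermediate (not isolated)
4 | (2E)-1-[4-(benzyloxy)-2-hydroxyphenyl]-3-[4-(benzyloxy)phenyl]prop-2-en-1-one | O=C(/C=C/c1ccc(OCc2ccccc2)cc1)c1ccc(OCc2ccccc2)cc1O | intermediate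
5 | rac-(2R,3R)-7-(benzyloxy)-2-[4-(benzyloxy)phenyl]-3-hydroxy-2,3-dihydro-4H-chromen-4-one (trans; racemate, one enantiomer drawn) | c1ccccc1COc1ccc([C@H]2Oc3cc(OCc4ccccc4)ccc3C(=O)[C@@H]2O)cc1 | intermediate (not isolated)
6 | 7-(benzyloxy)-2-[4-(benzyloxy)phenyl]-3-hydroxy-4H-chromen-4-one | O=c1c(O)c(-c2ccc(OCc3ccccc3)cc2)oc2cc(OCc3ccccc3)ccc12 | intermediate
7 | 3,7-dihydroxy-2-(4-hydroxyphenyl)-4H-chromen-4-one (resokaempferol) | O=c1c(O)c(-c2ccc(O)cc2)oc2cc(O)ccc12 | intermediate
8 | 2-[4-(acetyloxy)phenyl]-4-oxo-4H-chromene-3,7-diyl diacetate | CC(=O)Oc1ccc(-c2oc3cc(OC(C)=O)ccc3c(=O)c2OC(C)=O)cc1 | intermediate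
9 | (2R,3S)-2-[4-(acetyloxy)phenyl]-4-oxo-3,4-dihydro-2H-chromene-3,7-diyl diacetate (2,3-cis) | CC(=O)Oc1ccc([C@H]2Oc3cc(OC(C)=O)ccc3C(=O)[C@H]2OC(C)=O)cc1 | intermediate
10 | (2R,3R,4R)-2-[4-(acetyloxy)phenyl]-4-hydroxy-3,4-dihydro-2H-chromene-3,7-diyl diacetate (all-cis) | CC(=O)Oc1ccc([C@H]2Oc3cc(OC(C)=O)ccc3[C@@H](O)[C@H]2OC(C)=O)cc1 | intermediate
11 | (2R,3R,4R)-2-(4-hydroxyphenyl)-3,4-dihydro-2H-chromene-3,4,7-triol (2,3-cis-3,4-cis) | Oc1ccc([C@H]2Oc3cc(O)ccc3[C@@H](O)[C@H]2O)cc1 | intermediate
12 | piceatannol, 4-[(E)-2-(3,5-dihydroxyphenyl)ethenyl]benzene-1,2-diol | Oc1cc(O)cc(/C=C/c2ccc(O)c(O)c2)c1 | starting material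
13 | (2R,3R)-3,7-dihydroxy-2-(4-hydroxyphenyl)-3,4-dihydro-2H-chromen-4-ylium (C4 benzylic cation) | Oc1ccc([C@H]2Oc3cc(O)ccc3[CH+][C@H]2O)cc1 | intermediate (not isolated)
14 | (2R,3R,4R)-4-{2-[(E)-2-(3,4-dihydroxyphenyl)ethenyl]-4,6-dihydroxyphenyl}-2-(4-hydroxyphenyl)-3,4-dihydro-2H-chromene-3,7-diol | Oc1ccc([C@H]2Oc3cc(O)ccc3[C@H](c3c(O)cc(O)cc3/C=C/c3ccc(O)c(O)c3)[C@H]2O)cc1 | target

**Count**
Total steps: 8. Longest linear sequence: 8 steps (1 and 2 to 14); 12 is a bought partner that enters in step 8.

**Three steps most likely to fail**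

The asymmetric hydrogenation (step 5, the proposed new step). The tetrasubstituted pyrone alkene may not turn over, or the ee may be low. The fallback uses known chemistry, sets out from 8 and comes back at 10. Compound 8 is hydrogenated over neutral-washed Raney Ni (H2 100 bar, EtOAc/EtOH, 80 °C), the classical heterogeneous reduction of flavonols. It delivers both molecules of H2 to one face and gives the racemic all-cis alcohol, that is 10 together with its mirror image (2S,3S,4S)-2-[4-(acetyloxy)phenyl]-4-hydroxy-3,4-dihydro-2H-chromene-3,7-diyl diacetate F1. Preparative chiral SFC on an amylose carbamate phase separates the two; F1 is discarded and 10 goes on to step 7. Absolute control then comes from resolution instead of a catalyst, at the cost of half the material.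

The deacetylation (step 7). The free flavan-3,4-diol 11 is a labile leucoanthocyanidin and may oligomerise or oxidise under base. The fallback sets out from 10 and comes back at 14. Compound 10 is stirred in dry MeOH containing HCl made from acetyl chloride (0 °C → rt, 24 h). Acid transesterification removes the three acetates and SN1 solvolysis exchanges the 4-OH for OMe, giving (2R,3R,4S)-2-(4-hydroxyphenyl)-4-methoxy-3,4-dihydro-2H-chromene-3,7-diol F2 (its C4 epimer is equally usable). This bench-stable methyl ether never sees base and takes the place of 11 under the step 8 conditions, where it ionises to the same cation 13 and gives 14.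

The Friedel–Crafts coupling (step 8). Self-condensation of 11, acid-promoted side reactions of the stilbene, or low conversion may lower the yield. The fallback sets out from 11 and comes back at 14. Compound 11 is first captured with phenylmethanethiol (AcOH, EtOH, 70 °C) as the purifiable 3,4-trans thioether (2R,3S,4S)-4-(benzylsulfanyl)-2-(4-hydroxyphenyl)-3,4-dihydro-2H-chromene-3,7-diol F3. F3 and 12 (4 equiv) are then treated with AgBF4 (2.5 equiv) in THF at 0 °C. Thiophilic activation releases cation 13 without protic acid and in the presence of excess nucleophile, and attack trans to the 3-OH gives 14.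

**Further compounds**
F1 | step 5 | (2S,3S,4S)-2-[4-(acetyloxy)phenyl]-4-hydroxy-3,4-dihydro-2H-chromene-3,7-diyl diacetate | CC(=O)Oc1ccc([C@@H]2Oc3cc(OC(C)=O)ccc3[C@H](O)[C@@H]2OC(C)=O)cc1
F2 | step 7 | (2R,3R,4S)-2-(4-hydroxyphenyl)-4-methoxy-3,4-dihydro-2H-chromene-3,7-diol | Oc1ccc([C@H]2Oc3cc(O)ccc3[C@H](OC)[C@H]2O)cc1
F3 | step 8 | (2R,3S,4S)-4-(benzylsulfanyl)-2-(4-hydroxyphenyl)-3,4-dihydro-2H-chromene-3,7-diol | Oc1ccc([C@H]2Oc3cc(O)ccc3[C@H](SCc3ccccc3)[C@H]2O)cc1
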